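**Retrosynthetic overview**

1. Target 19 ⇐ removal of four methoxymethyl (MOM) ethers and re-oxidation of a temporary C4 carbinol ⇐ cis-(3R,4R)-isoflavan-4-ol 17.
2. 17 ⇐ one-pot construction of ring C from the acyclic deoxybenzoin 13 and ethyl formate: formylation at C3, closure of the O1–C8a bond by displacement of fluoride on ring A, then transfer hydrogenation of C2=C3 and C4=O with dynamic kinetic resolution.
3. Enabling feature: the C4 carbonyl sits ortho to C8a of ring A and activates a C8a–F bond for addition–elimination (the ring-A oxygens at C5 and C7 are meta to C8a and do not deactivate it); the same carbonyl together with ring B makes C3–H acidic, which serves first for formylation and then for the racemisation that the dynamic resolution needs.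
4. 13 ⇐ Pd-catalysed α-arylation joining the ring-A acetophenone 6 (from mirror-symmetric 5-fluororesorcinol, whose symmetry fixes the 6-methyl pattern) with the ring-B bromide 12 (from 4,6-dibromoresorcinol and geranyl bromide).
5. Ring order: rings A and B are bought as arenes; ring C is the only ring formed, in step 7.

Key step: step 7

Assumption: 5-fluorobenzene-1,3-diol, 4,6-dibromobenzene-1,3-diol and geranyl bromide are taken as commercial, and the stereodescriptor of the target is read as 3R.

**Route**

Step 1
Reactants: 1 5-fluorobenzene-1,3-diol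
Product: 2 1-fluoro-3,5-bis(methoxymethoxy)benzene
Conditions: MOMCl, i-Pr2NEt, CH2Cl2, 0 °C → rt
Reagents that add atoms: chloromethyl methyl ether, COCCl
Why: Double O-alkylation of the phenols with chloromethyl methyl ether (Williamson-type acetal ether formation) installs groups that survive organolithium, palladium, hydride and oxidation chemistry and that direct the two metalations that follow; no stereocentre is involved.

Step 2
Reactants: 2 1-fluoro-3,5-bis(methoxymethoxy)benzene
Product: 4 5-fluoro-1,3-bis(methoxymethoxy)-2-methylbenzene, via aryllithium 3 (not isolated)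
Conditions: n-BuLi, TMEDA, Et2O, −20 → 0 °C; MeI, −78 °C → rt
Reagents that add atoms: iodomethane, CI
Why: Directed ortho-metalation under coordination control should place lithium on the carbon flanked by both methoxymethoxy groups (two cooperating directing groups outweigh the single fluorine at the alternative site in a weakly coordinating solvent), and the aryllithium is methylated by SN2 attack on MeI to give the methyl group that becomes C6–CH3.

Step 3
Reactants: 4 5-fluoro-1,3-bis(methoxymethoxy)-2-methylbenzene
Product: 6 1-[6-fluoro-2,4-bis(methoxymethoxy)-3-methylphenyl]ethan-1-one, via aryllithium 5 (not isolated)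
Conditions: n-BuLi, THF, −78 °C; MeC(O)N(OMe)Me, −78 °C; H2O
Reagents that add atoms: N-methoxy-N-methylacetamide, CON(C)C(C)=O
Why: A second directed ortho-metalation can only occur at the two equivalent ring C–H positions left, each between fluorine and a methoxymethoxy group, and Weinreb ketone synthesis (stable chelated tetrahedral adduct, no over-addition) then gives the acetophenone, the low temperature keeping the ortho-fluoroaryllithium from eliminating LiF.

Step 4
Reactants: 7 4,6-dibromobenzene-1,3-diol
Product: 8 1,5-dibromo-2,4-bis(methoxymethoxy)benzene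
Conditions: MOMCl, i-Pr2NEt, CH2Cl2, 0 °C → rt
Reagents that add atoms: chloromethyl methyl ether, COCCl
Why: The same Williamson-type acetal ether formation as in step 1 protects both phenols of ring B with groups that tolerate the halogen–metal exchange and all later steps.

Step 5
Reactants: 8 1,5-dibromo-2,4-bis(methoxymethoxy)benzene; 9 geranyl bromide, (2E)-1-bromo-3,7-dimethylocta-2,6-diene
Product: 12 1-bromo-5-[(2E)-3,7-dimethylocta-2,6-dien-1-yl]-2,4-bis(methoxymethoxy)benzene, via aryllithium 10 (not isolated), via arylcopper 11 (not isolated)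
Conditions: n-BuLi (1.0 equiv), THF, −78 °C; CuBr·SMe2; 9, −78 → 0 °C
Reagents that add atoms: none
Why: Bromine–lithium exchange on one of the two equivalent C–Br bonds (the aryllithium formed resists a second exchange), transmetalation to monovalent copper and SN2 allylation at the unhindered CH2 of geranyl bromide should give the linear geranyl arene with the 2E alkene unchanged.

Step 6
Reactants: 6 1-[6-fluoro-2,4-bis(methoxymethoxy)-3-methylphenyl]ethan-1-one; 12 1-bromo-5-[(2E)-3,7-dimethylocta-2,6-dien-1-yl]-2,4-bis(methoxymethoxy)benzene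
Product: 13 2-{5-[(2E)-3,7-dimethylocta-2,6-dien-1-yl]-2,4-bis(methoxymethoxy)phenyl}-1-[6-fluoro-2,4-bis(methoxymethoxy)-3-methylphenyl]ethan-1-one
Conditions: Pd2(dba)3, XPhos, K3PO4, toluene, 80 °C
Reagents that add atoms: none
Why: Palladium-catalysed α-arylation of a methyl ketone (Buchwald–Hartwig type: oxidative addition of the C–Br bond to zerovalent palladium, enolate binding, reductive elimination) forms the C3–C1' bond, the bulky biaryl phosphine and the ortho substituent of the aryl group stopping at monoarylation and the mild base K3PO4 leaving the C–F bond and the acetals untouched.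

Step 7
Reactants: 13 2-{5-[(2E)-3,7-dimethylocta-2,6-dien-1-yl]-2,4-bis(methoxymethoxy)phenyl}-1-[6-fluoro-2,4-bis(methoxymethoxy)-3-methylphenyl]ethan-1-one
Product: 17 (3R,4R)-3-{5-[(2E)-3,7-dimethylocta-2,6-dien-1-yl]-2,4-bis(methoxymethoxy)phenyl}-5,7-bis(methoxymethoxy)-6-methyl-3,4-dihydro-2H-chromen-4-ol (cis), via sodium enolate 14 (not isolated), via isoflavone 15 (not isolated), via racemic isoflavanone 16 (not isolated)
Conditions: NaH, HCO2Et, THF, 0 °C → rt; DMF, 80 °C; then HCO2H/Et3N (1:1.2), RuCl[(R,R)-TsDPEN](p-cymene) (5 mol %), 40 °C, one pot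
Reagents that add atoms: ethyl formate, CCOC=O
Why: Claisen formylation of the C3 methylene (acidified by the C4 carbonyl and by ring B) gives the sodium enolate 14, whose formyl oxygen adds to C8a of ring A, ortho to the C4 carbonyl, and expels fluoride (SNAr addition–elimination) to give isoflavone 15; the formic acid/triethylamine mixture then neutralises the base and the ruthenium hydride reduces first C2=C3 (to 16) and then the C4 carbonyl. The closest known reaction types are the base-mediated cyclisation of 1-(2-fluoroaryl)-1,3-dicarbonyl enolates to chromones and flavones and the Noyori–Ikariya transfer hydrogenation of isoflavones and isoflavanones to cis-isoflavan-4-ols with dynamic kinetic resolution. Ring C closes by a six-membered ipso attack of oxygen on C8a (6-exo-trig with respect to C8a=C8, the negative charge of the Meisenheimer adduct being taken up through C4a by the C4 carbonyl), driven by formation of the aromatic pyranone. C3 and C4 are both set by the catalyst: 16 should racemise at C3 through its enol in the amine-buffered medium faster than it is reduced, and the (R,R)-TsDPEN ligand is expected to transfer hydride to C4 of the 3R enantiomer only, on the face anti to the ring-B aryl group, which gives the cis-(3R,4R) alcohol. The step needs oxygen to enter at C8a and not at the other carbon ortho to the ketone (6-methyl versus 8-methyl chromanone), and the substrate secures this because only C8a bears a leaving group, a consequence of the mirror-symmetric arene 4 used for ring A, while the oxygens at C5 and C7 are meta to C8a and do not deactivate it. The E and Z forms of 14 equilibrate and both enantiomers of 16 are consumed, so the isomer mixtures funnel into one product, and the isolated trisubstituted geranyl alkenes are not touched by the transfer-hydrogenation catalyst.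

Step 8
Reactants: 17 (3R,4R)-3-{5-[(2E)-3,7-dimethylocta-2,6-dien-1-yl]-2,4-bis(methoxymethoxy)phenyl}-5,7-bis(methoxymethoxy)-6-methyl-3,4-dihydro-2H-chromen-4-ol
Product: 18 (3R)-3-{5-[(2E)-3,7-dimethylocta-2,6-dien-1-yl]-2,4-bis(methoxymethoxy)phenyl}-5,7-bis(methoxymethoxy)-6-methyl-2,3-dihydro-4H-chromen-4-one
Conditions: Dess–Martin periodinane, CH2Cl2, 0 °C → rt
Reagents that add atoms: none
Why: Dess–Martin oxidation converts the temporary C4 carbinol back into the C4 ketone under non-basic conditions at low temperature, so the 3R centre set in step 7, which is now alpha to the carbonyl, should not enolise and no other group is affected.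

Step 9
Reactants: 18 (3R)-3-{5-[(2E)-3,7-dimethylocta-2,6-dien-1-yl]-2,4-bis(methoxymethoxy)phenyl}-5,7-bis(methoxymethoxy)-6-methyl-2,3-dihydro-4H-chromen-4-one
Product: 19 (3R)-3-{5-[(2E)-3,7-dimethylocta-2,6-dien-1-yl]-2,4-dihydroxyphenyl}-5,7-dihydroxy-6-methyl-2,3-dihydro-4H-chromen-4-one (CNP0348256.1)
Conditions: ZnBr2, n-PrSH, CH2Cl2, 0 °C
Reagents that add atoms: none
Why: Lewis-acid-assisted thiolysis of the four aryl methoxymethyl ethers (ZnBr2 activates the acetal, the thiol captures the methoxymethyl cation) is fast at 0 °C under non-basic, non-protic conditions, which should preserve the enolisable 3R centre and leave the geranyl alkenes unprotonated.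

**Compound list**

1 | 5-fluorobenzene-1,3-diol (5-fluororesorcinol) | Oc1cc(O)cc(F)c1 | starting material
2 | 1-fluoro-3,5-bis(methoxymethoxy)benzene | COCOc1cc(OCOC)cc(F)c1 | intermediate
3 | [4-fluoro-2,6-bis(methoxymethoxy)phenyl]lithium | COCOc1cc(F)cc(OCOC)c1[Li] | intermediate
4 | 5-fluoro-1,3-bis(methoxymethoxy)-2-methylbenzene | COCOc1cc(F)cc(OCOC)c1C | intermediate
5 | [6-fluoro-2,4-bis(methoxymethoxy)-3-methylphenyl]lithium | COCOc1cc(F)c([Li])c(OCOC)c1C | intermediate
6 | 1-[6-fluoro-2,4-bis(methoxymethoxy)-3-methylphenyl]ethan-1-one | CC(=O)c1c(F)cc(OCOC)c(C)c1OCOC | intermediate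
7 | 4,6-dibromobenzene-1,3-diol (4,6-dibromoresorcinol) | Oc1cc(O)c(Br)cc1Br | starting material
8 | 1,5-dibromo-2,4-bis(methoxymethoxy)benzene | COCOc1cc(OCOC)c(Br)cc1Br | intermediate
9 | geranyl bromide, (2E)-1-bromo-3,7-dimethylocta-2,6-diene | CC(C)=CCC/C(C)=C/CBr | starting material
10 | [5-bromo-2,4-bis(methoxymethoxy)phenyl]lithium | COCOc1cc(OCOC)c(Br)cc1[Li] | intermediate
11 | [5-bromo-2,4-bis(methoxymethoxy)phenyl]copper | COCOc1cc(OCOC)c(Br)cc1[Cu] | intermediate
12 | 1-bromo-5-[(2E)-3,7-dimethylocta-2,6-dien-1-yl]-2,4-bis(methoxymethoxy)benzene | CC(C)=CCC/C(C)=C/Cc1cc(Br)c(OCOC)cc1OCOC | intermediate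
13 | 2-{5-[(2E)-3,7-dimethylocta-2,6-dien-1-yl]-2,4-bis(methoxymethoxy)phenyl}-1-[6-fluoro-2,4-bis(methoxymethoxy)-3-methylphenyl]ethan-1-one | CC(C)=CCC/C(C)=C/Cc1cc(CC(=O)c2c(F)cc(OCOC)c(C)c2OCOC)c(OCOC)cc1OCOC | intermediate
14 | sodium (1Z)-2-{5-[(2E)-3,7-dimethylocta-2,6-dien-1-yl]-2,4-bis(methoxymethoxy)phenyl}-3-[6-fluoro-2,4-bis(methoxymethoxy)-3-methylphenyl]-3-oxoprop-1-en-1-olate | CC(C)=CCC/C(C)=C/Cc1cc(/C(=C/[O-])C(=O)c2c(F)cc(OCOC)c(C)c2OCOC)c(OCOC)cc1OCOC.[Na+] | intermediate
15 | 3-{5-[(2E)-3,7-dimethylocta-2,6-dien-1-yl]-2,4-bis(methoxymethoxy)phenyl}-5,7-bis(methoxymethoxy)-6-methyl-4H-chromen-4-one | CC(C)=CCC/C(C)=C/Cc1cc(-c2coc3cc(OCOC)c(C)c(OCOC)c3c2=O)c(OCOC)cc1OCOC | intermediate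
16 | rac-3-{5-[(2E)-3,7-dimethylocta-2,6-dien-1-yl]-2,4-bis(methoxymethoxy)phenyl}-5,7-bis(methoxymethoxy)-6-methyl-2,3-dihydro-4H-chromen-4-one | CC(C)=CCC/C(C)=C/Cc1cc(C2COc3cc(OCOC)c(C)c(OCOC)c3C2=O)c(OCOC)cc1OCOC | intermediate
17 | (3R,4R)-3-{5-[(2E)-3,7-dimethylocta-2,6-dien-1-yl]-2,4-bis(methoxymethoxy)phenyl}-5,7-bis(methoxymethoxy)-6-methyl-3,4-dihydro-2H-chromen-4-ol (cis) | CC(C)=CCC/C(C)=C/Cc1cc([C@@H]2COc3cc(OCOC)c(C)c(OCOC)c3[C@@H]2O)c(OCOC)cc1OCOC | intermediate
18 | (3R)-3-{5-[(2E)-3,7-dimethylocta-2,6-dien-1-yl]-2,4-bis(methoxymethoxy)phenyl}-5,7-bis(methoxymethoxy)-6-methyl-2,3-dihydro-4H-chromen-4-one | CC(C)=CCC/C(C)=C/Cc1cc([C@@H]2COc3cc(OCOC)c(C)c(OCOC)c3C2=O)c(OCOC)cc1OCOC | intermediate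
19 | (3R)-3-{5-[(2E)-3,7-dimethylocta-2,6-dien-1-yl]-2,4-dihydroxyphenyl}-5,7-dihydroxy-6-methyl-2,3-dihydro-4H-chromen-4-one | CC(C)=CCC/C(C)=C/Cc1cc([C@@H]2COc3cc(O)c(C)c(O)c3C2=O)c(O)cc1O | target

**Step count and risks**

Total step count: 9. Longest linear sequence: 7 steps (steps 1, 2, 3, 6, 7, 8, 9, from compound 1).

The three steps most likely to fail:

Step 7. The fluoride displacement may be slow or incomplete, because the delocalised formyl enolate is a weak oxygen nucleophile and the doubly ortho-substituted aryl ketone is twisted out of conjugation and activates C8a less. Ethoxide may compete for the C–F bond, and the salts of the first stage may inhibit the ruthenium catalyst so that the reduction stalls. The fallback sets out from 13 and changes both the one-carbon unit and the nucleophile. Aldol hydroxymethylation with paraformaldehyde and K2CO3 in DMF at 60 °C should give the racemic β-hydroxy ketone rac-2-{5-[(2E)-3,7-dimethylocta-2,6-dien-1-yl]-2,4-bis(methoxymethoxy)phenyl}-1-[6-fluoro-2,4-bis(methoxymethoxy)-3-methylphenyl]-3-hydroxypropan-1-one F1. Its primary alkoxide, a far stronger nucleophile, closes the same oxygen-to-C8a bond in the same flask to give racemic isoflavanone 16, which is isolated. In a separate flask 16 is then reduced with RuCl[(R,R)-TsDPEN](p-cymene) and HCO2H/Et3N under dynamic kinetic resolution, and the route is rejoined at 17. Should the catalyst deliver the opposite sense of induction, its (S,S) enantiomer would be used.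

Step 9. Enolisation at C3 under Lewis-acidic conditions may erode enantiomeric purity, and the geranyl chain may cyclise onto the freed neighbouring phenol. The fallback exchanges the protecting groups before the stereocentre exists. It sets out from isoflavone 15, obtained by stopping step 7 after its first stage and isolating 15. ZnBr2/n-PrSH in CH2Cl2 removes the four acetals to give the tetrahydroxyisoflavone 3-{5-[(2E)-3,7-dimethylocta-2,6-dien-1-yl]-2,4-dihydroxyphenyl}-5,7-dihydroxy-6-methyl-4H-chromen-4-one F2. TBSOTf and 2,6-lutidine in CH2Cl2 give the tetrakis(tert-butyldimethylsilyl) ether of that isoflavone F3. Transfer hydrogenation under the conditions of the second stage of step 7 should give the cis-(3R,4R)-tetrakis(silyloxy)isoflavan-4-ol F4. Dess–Martin oxidation gives the (3R)-tetrakis(silyloxy)isoflavanone F5. HF·pyridine in THF/pyridine at 0 °C then removes the silyl groups under buffered conditions that neither enolise C3 nor protonate the alkenes, and the route is rejoined at 19.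

Step 2. Metalation may occur between fluorine and one methoxymethoxy group instead of between the two acetal groups, which would methylate the wrong carbon and, on warming, lead to loss of LiF from the ortho-fluoroaryllithium. The fallback sets out from 1 and uses a stronger directing group. ClC(O)NEt2 and K2CO3 in MeCN give 5-fluoro-1,3-phenylene bis(diethylcarbamate) F6. s-BuLi/TMEDA in THF at −78 °C, followed by MeI at that temperature, should metalate between the two carbamates (the strongest oxygen-based directing groups) and give 5-fluoro-2-methyl-1,3-phenylene bis(diethylcarbamate) F7. NaOH in EtOH at reflux cleaves the carbamates to 5-fluoro-2-methylbenzene-1,3-diol F8, and MOMCl/i-Pr2NEt as in step 1 rejoins the route at 4.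

**Further compounds**

F1 | step 7 | rac-2-{5-[(2E)-3,7-dimethylocta-2,6-dien-1-yl]-2,4-bis(methoxymethoxy)phenyl}-1-[6-fluoro-2,4-bis(methoxymethoxy)-3-methylphenyl]-3-hydroxypropan-1-one | CC(C)=CCC/C(C)=C/Cc1cc(C(CO)C(=O)c2c(F)cc(OCOC)c(C)c2OCOC)c(OCOC)cc1OCOC
F2 | step 9 | 3-{5-[(2E)-3,7-dimethylocta-2,6-dien-1-yl]-2,4-dihydroxyphenyl}-5,7-dihydroxy-6-methyl-4H-chromen-4-one | CC(C)=CCC/C(C)=C/Cc1cc(-c2coc3cc(O)c(C)c(O)c3c2=O)c(O)cc1O
F3 | step 9 | 3-{2,4-bis(tert-butyldimethylsilyloxy)-5-[(2E)-3,7-dimethylocta-2,6-dien-1-yl]phenyl}-5,7-bis(tert-butyldimethylsilyloxy)-6-methyl-4H-chromen-4-one | CC(C)=CCC/C(C)=C/Cc1cc(-c2coc3cc(O[Si](C)(C)C(C)(C)C)c(C)c(O[Si](C)(C)C(C)(C)C)c3c2=O)c(O[Si](C)(C)C(C)(C)C)cc1O[Si](C)(C)C(C)(C)C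
F4 | step 9 | (3R,4R)-3-{2,4-bis(tert-butyldimethylsilyloxy)-5-[(2E)-3,7-dimethylocta-2,6-dien-1-yl]phenyl}-5,7-bis(tert-butyldimethylsilyloxy)-6-methyl-3,4-dihydro-2H-chromen-4-ol | CC(C)=CCC/C(C)=C/Cc1cc([C@@H]2COc3cc(O[Si](C)(C)C(C)(C)C)c(C)c(O[Si](C)(C)C(C)(C)C)c3[C@@H]2O)c(O[Si](C)(C)C(C)(C)C)cc1O[Si](C)(C)C(C)(C)C
F5 | step 9 | (3R)-3-{2,4-bis(tert-butyldimethylsilyloxy)-5-[(2E)-3,7-dimethylocta-2,6-dien-1-yl]phenyl}-5,7-bis(tert-butyldimethylsilyloxy)-6-methyl-2,3-dihydro-4H-chromen-4-one | CC(C)=CCC/C(C)=C/Cc1cc([C@@H]2COc3cc(O[Si](C)(C)C(C)(C)C)c(C)c(O[Si](C)(C)C(C)(C)C)c3C2=O)c(O[Si](C)(C)C(C)(C)C)cc1O[Si](C)(C)C(C)(C)C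
F6 | step 2 | 5-fluoro-1,3-phenylene bis(diethylcarbamate) | CCN(CC)C(=O)Oc1cc(F)cc(OC(=O)N(CC)CC)c1
F7 | step 2 | 5-fluoro-2-methyl-1,3-phenylene bis(diethylcarbamate) | CCN(CC)C(=O)Oc1cc(F)cc(OC(=O)N(CC)CC)c1C
F8 | step 2 | 5-fluoro-2-methylbenzene-1,3-diol | Cc1c(O)cc(F)cc1O
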